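**Retrosynthetic overview**
1. Target 28 ← 27 (desilylation of O14) ← 26 (isobutyrylation of the C3 carbinol).
2. Key disconnection C3–C4: the ten-membered carbocycle (ring C) is closed last, by intramolecular Nozaki–Hiyama–Kishi addition of the iodinated butenolide carbon C4 of seco-aldehyde 25 to its C3 aldehyde.
3. Enabling feature: C3, the carbinol carbon that carries the isobutyrate, sits directly on C4, the α-carbon of the butenolide ring O–C15(=O)–C4=C5–C6. This is an allylic alcohol whose alkene is locked in a five-membered lactone (C15 and C6 cis), the retron of an alkenylmetal–aldehyde addition, and it can only give the carbocycle with C3 and C6 trans on C4=C5.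
4. Butenolide (ring B, second) ← γ-hydroxy alkynoate 21 (syn-hydrostannation, lactonization, iododestannylation) ← ynone 20 (reagent-controlled reduction sets C6) ← α-methylene acid 15.
5. α-Methylene-γ-butyrolactone (ring A, first) ← auxiliary-controlled syn-aldol of succinyl imide 10 with aldehyde 8 (C7, C8), lactonization, decarboxylative methylenation; C10 ← auxiliary-controlled alkylation of 3.

Key step: step 15

Remark: germacrane numbering is used (carbocycle C1–C10 with C3 bearing the ester oxygen, C4=C5 the butenolide alkene, O6 and O8 the lactone oxygens, C10 bearing C14H2OH; C11(=C13H2)–C12(=O) the methylene lactone; C15 the butenolide carbonyl), and 1, 2, 4, 9, 16 and 17 are taken as commercial.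

Step 1
Reactants: 1 (4S)-4-benzyl-1,3-oxazolidin-2-one; 2 hex-5-enoyl chloride
Product: 3 (4S)-4-benzyl-3-(hex-5-enoyl)-1,3-oxazolidin-2-one
Conditions: n-BuLi, THF, −78 °C; then 2, −78 → 0 °C
Reagents that add atoms: none
Why: N-acylation of the lithium salt of the oxazolidinone by an acid chloride is a clean acyl substitution and attaches the auxiliary that will control C10; no stereocenter is formed.

Step 2
Reactants: 3 (4S)-4-benzyl-3-(hex-5-enoyl)-1,3-oxazolidin-2-one; 4 tert-butyl bromoacetate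
Product: 5 tert-butyl (3R)-3-{[(4S)-4-benzyl-2-oxo-1,3-oxazolidin-3-yl]carbonyl}hept-6-enoate
Conditions: NaN(SiMe3)2, THF, −78 °C; then 4, −78 → −40 °C
Reagents that add atoms: none
Why: Evans asymmetric alkylation: the chelated Z-sodium enolate of 3 is attacked by the reactive α-bromo ester on the face opposite the benzyl group, which sets C10 with the R configuration.

Step 3
Reactants: 5 tert-butyl (3R)-3-{[(4S)-4-benzyl-2-oxo-1,3-oxazolidin-3-yl]carbonyl}hept-6-enoate
Product: 6 tert-butyl (3R)-3-(hydroxymethyl)hept-6-enoate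
Conditions: LiBH4, MeOH (1 equiv), THF, 0 °C
Reagents that add atoms: none
Why: Reductive cleavage of an N-acyloxazolidinone with LiBH4 reduces the activated exocyclic imide carbonyl to the primary alcohol (C14) while the hindered tert-butyl ester and the C10 center are untouched, and auxiliary 1 is returned.

Step 4
Reactants: 6 tert-butyl (3R)-3-(hydroxymethyl)hept-6-enoate
Product: 7 tert-butyl (3R)-3-({[tert-butyl(diphenyl)silyl]oxy}methyl)hept-6-enoate
Conditions: t-BuPh2SiCl, imidazole, DMF, 25 °C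
Reagents that add atoms: tert-butyl(chloro)diphenylsilane, CC(C)(C)[Si](Cl)(c1ccccc1)c1ccccc1
Why: Silyl ether formation at the unhindered primary hydroxyl; the robust tert-butyldiphenylsilyl group is chosen to outlast the hot basic carboxylation, the acid chloride and the chromium step.

Step 5
Reactants: 7 tert-butyl (3R)-3-({[tert-butyl(diphenyl)silyl]oxy}methyl)hept-6-enoate
Product: 8 (3R)-3-({[tert-butyl(diphenyl)silyl]oxy}methyl)hept-6-enal
Conditions: i-Bu2AlH, toluene, −78 °C; aq. potassium sodium tartrate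
Reagents that add atoms: none
Why: Partial reduction of the ester with i-Bu2AlH at −78 °C stops at the aluminium hemiacetal, which releases the C8 aldehyde only on work-up; no stereocenter is touched.

Step 6
Reactants: 1 (4S)-4-benzyl-1,3-oxazolidin-2-one; 9 methyl 4-chloro-4-oxobutanoate
Product: 10 methyl 4-[(4S)-4-benzyl-2-oxo-1,3-oxazolidin-3-yl]-4-oxobutanoate
Conditions: n-BuLi, THF, −78 °C; then 9, −78 → 0 °C
Reagents that add atoms: none
Why: N-acylation as in step 1 gives the succinyl imide, whose imide α-methylene (the future C7) is the only position enolized by the boron triflate.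

Step 7
Reactants: 10 methyl 4-[(4S)-4-benzyl-2-oxo-1,3-oxazolidin-3-yl]-4-oxobutanoate; 8 (3R)-3-({[tert-butyl(diphenyl)silyl]oxy}methyl)hept-6-enal
Product: 12 (4S)-4-benzyl-3-{[(2R,3S)-2-[(2R)-2-({[tert-butyl(diphenyl)silyl]oxy}methyl)hex-5-en-1-yl]-5-oxooxolan-3-yl]carbonyl}-1,3-oxazolidin-2-one, via aldol adduct 11 (not isolated)
Conditions: n-Bu2BOTf, i-Pr2NEt, CH2Cl2, −78 → 0 °C; then 8, −78 → 0 °C; H2O2, pH 7 buffer, MeOH; then TsOH (cat.), CH2Cl2, 25 °C
Reagents that add atoms: none
Why: Evans syn-aldol reaction: the Z-dibutylboron enolate of 10 adds to 8 through a closed chair transition state on the enolate face away from the benzyl group, which sets C7 (S) and C8 (R) syn, and the C8 hydroxyl of 11 then closes onto the methyl ester (5-exo-trig lactonization) to give the trans-disubstituted γ-lactone (ring A).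

Step 8
Reactants: 12 (4S)-4-benzyl-3-{[(2R,3S)-2-[(2R)-2-({[tert-butyl(diphenyl)silyl]oxy}methyl)hex-5-en-1-yl]-5-oxooxolan-3-yl]carbonyl}-1,3-oxazolidin-2-one
Product: 13 (2R,3S)-2-[(2R)-2-({[tert-butyl(diphenyl)silyl]oxy}methyl)hex-5-en-1-yl]-5-oxooxolane-3-carboxylic acid
Conditions: LiOH, H2O2, THF/H2O, 0 °C; Na2SO3; then HCl to pH 2
Reagents that add atoms: hydrogen peroxide (as LiOOH), OO
Why: Hydroperoxide-mediated hydrolysis of the N-acyloxazolidinone attacks the exocyclic carbonyl selectively, any lactone opened by hydroxide recloses on acidification, and the trans arrangement at C7/C8 is the thermodynamically favored one, so no epimer is expected.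

Step 9
Reactants: 13 (2R,3S)-2-[(2R)-2-({[tert-butyl(diphenyl)silyl]oxy}methyl)hex-5-en-1-yl]-5-oxooxolane-3-carboxylic acid
Product: 15 (2R,3S)-2-[(2R)-2-({[tert-butyl(diphenyl)silyl]oxy}methyl)hex-5-en-1-yl]-4-methylidene-5-oxooxolane-3-carboxylic acid, via malonic half acid 14 (not isolated)
Conditions: MeOMgOCO2Me (2 M in DMF), 135 °C; aq. HCl; then 37% aq. HCHO, PhNHMe, NaOAc, AcOH, 25 °C
Reagents that add atoms: formaldehyde, C=O; methoxymagnesium methyl carbonate, COC(=O)O[Mg]OC (its CO2 unit is in 14 only)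
Why: Decarboxylative α-methylenation: the magnesium methyl carbonate carboxylates the lactone α-position C11 as its chelated malonate, and the Mannich reaction with formaldehyde and N-methylaniline followed by decarboxylative elimination installs the exocyclic methylene without touching C7 or C8, as is standard for paraconic acids.

Step 10
Reactants: 16 methyl prop-2-ynoate; 17 tributyl(methoxy)stannane
Product: 18 methyl 3-(tributylstannyl)prop-2-ynoate
Conditions: neat, 25 °C, MeOH removed under vacuum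
Reagents that add atoms: none
Why: Stannylation of the acidic terminal alkyne by the tin methoxide is an acid–base exchange driven by removal of methanol.

Step 11
Reactants: 15 (2R,3S)-2-[(2R)-2-({[tert-butyl(diphenyl)silyl]oxy}methyl)hex-5-en-1-yl]-4-methylidene-5-oxooxolane-3-carboxylic acid; 18 methyl 3-(tributylstannyl)prop-2-ynoate
Product: 20 methyl 4-[(2R,3S)-2-[(2R)-2-({[tert-butyl(diphenyl)silyl]oxy}methyl)hex-5-en-1-yl]-4-methylidene-5-oxooxolan-3-yl]-4-oxobut-2-ynoate, via acid chloride 19 (not isolated)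
Conditions: 1-chloro-N,N,2-trimethylprop-1-en-1-amine, CH2Cl2, 0 → 25 °C; then 18, Pd2(dba)3 (cat.), tri(2-furyl)phosphine (cat.), toluene, 25–40 °C
Reagents that add atoms: 1-chloro-N,N,2-trimethylprop-1-en-1-amine, CC(C)=C(Cl)N(C)C (its chlorine is in 19 only)
Why: The α-chloroenamine converts the acid into the acid chloride without acid or base, and the Stille acylation (palladium-catalyzed coupling of an acid chloride with an alkynylstannane) forms the C6 ynone under neutral conditions, which protects the C7 center and the exocyclic alkene from base-induced isomerization.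

Step 12
Reactants: 20 methyl 4-[(2R,3S)-2-[(2R)-2-({[tert-butyl(diphenyl)silyl]oxy}methyl)hex-5-en-1-yl]-4-methylidene-5-oxooxolan-3-yl]-4-oxobut-2-ynoate
Product: 21 methyl (4S)-4-hydroxy-4-[(2R,3R)-2-[(2R)-2-({[tert-butyl(diphenyl)silyl]oxy}methyl)hex-5-en-1-yl]-4-methylidene-5-oxooxolan-3-yl]but-2-ynoate
Conditions: Ru(p-cymene)[(S,S)-TsNCH(Ph)CH(Ph)NH] (2 mol%), i-PrOH/CH2Cl2, 25 °C
Reagents that add atoms: none
Why: Noyori asymmetric transfer hydrogenation of an alkynyl ketone: the (S,S)-diamine ruthenium hydride delivers hydride under reagent control, the alkynyl group taking the place of the aryl group of the aryl ketone model, which sets C6 as the (S)-propargylic carbinol (the configuration that becomes 6R in the target) independently of the neighboring C7 center.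

Step 13
Reactants: 21 methyl (4S)-4-hydroxy-4-[(2R,3R)-2-[(2R)-2-({[tert-butyl(diphenyl)silyl]oxy}methyl)hex-5-en-1-yl]-4-methylidene-5-oxooxolan-3-yl]but-2-ynoate
Product: 24 (4S,5R)-5-[(2R)-2-({[tert-butyl(diphenyl)silyl]oxy}methyl)hex-5-en-1-yl]-4-[(2S)-4-iodo-5-oxo-2,5-dihydrofuran-2-yl]-3-methylideneoxolan-2-one, via hydroxy stannyl enoate 22 (not isolated), via stannyl butenolide 23 (not isolated)
Conditions: Pd(PPh3)4 (cat.), n-Bu3SnH, THF, 0 → 25 °C; then I2, CH2Cl2, 0 °C; aq. Na2S2O3
Reagents that add atoms: iodine, II; tributylstannane, CCCC[SnH](CCCC)CCCC (its tin is in 22 and 23 only)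
Why: Palladium-catalyzed syn-hydrostannation of the alkynoate places tin on C4 (α to the ester) and hydrogen on C5, so that the ester and the C6 hydroxyl are cis and lactonize to the butenolide (ring B), and iododestannylation then replaces tin by iodine at C4 with retention; C6 is not affected.

Step 14
Reactants: 24 (4S,5R)-5-[(2R)-2-({[tert-butyl(diphenyl)silyl]oxy}methyl)hex-5-en-1-yl]-4-[(2S)-4-iodo-5-oxo-2,5-dihydrofuran-2-yl]-3-methylideneoxolan-2-one
Product: 25 (4R)-4-({[tert-butyl(diphenyl)silyl]oxy}methyl)-5-[(2R,3S)-3-[(2S)-4-iodo-5-oxo-2,5-dihydrofuran-2-yl]-4-methylidene-5-oxooxolan-2-yl]pentanal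
Conditions: OsO4 (cat.), NaIO4, 2,6-lutidine, dioxane/H2O, 25 °C
Reagents that add atoms: sodium periodate (its oxygen reaches C3 by way of OsO4), [Na+].[O-]I(=O)(=O)=O
Why: Lemieux–Johnson oxidation: OsO4 dihydroxylates the electron-rich monosubstituted alkene much faster than the electron-poor exocyclic acrylate and the iodinated butenolide alkene, and periodate cleaves the diol to the C3 aldehyde.

Step 15
Reactants: 25 (4R)-4-({[tert-butyl(diphenyl)silyl]oxy}methyl)-5-[(2R,3S)-3-[(2S)-4-iodo-5-oxo-2,5-dihydrofuran-2-yl]-4-methylidene-5-oxooxolan-2-yl]pentanal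
Product: 26 (3S,6R,7S,8R,10R)-14-[tert-butyl(diphenyl)silyl]oxy-3-hydroxygermacra-4,11(13)-diene-12,8:15,6-diolide
Conditions: CrCl2 (10 equiv), NiCl2 (cat.), DMSO, 25 °C, 0.003 M, slow addition of 25
Reagents that add atoms: none
Why: CrCl2 reduces NiCl2 to zerovalent nickel, which inserts into the C4–I bond; transmetalation gives the alkenyl dichlorochromium species (trivalent chromium) at C4, and this non-basic nucleophile adds to the tethered C3 aldehyde, i.e. an intramolecular Nozaki–Hiyama–Kishi reaction, whose closest precedent is the closure of strained nine- to eleven-membered trans-cycloalkenols from alkenyl iodide aldehydes. Ring C closes in the 10-exo-trig mode by attack of the ring-locked sp2 carbon C4 on the carbonyl carbon C3; because the butenolide holds C15 and C6 cis, C3 and C6 are necessarily trans on C4=C5 and ring B becomes the two-atom bridge of an oxabicyclo[7.2.1] core, so one operation completes the tricyclic skeleton from two simple five-membered rings joined by one bond. The new stereocenter C3 is under substrate control: the C6 center forces the C7–C2 tether over one face of the planar butenolide, C2 therefore lies on that face in the transition state, and the carbonyl oxygen with its bulky chromium is expected to point to the open C5–H flank, opposed to the C15=O dipole, which gives 3S, whereas the alternative presses the chromium alkoxide against the lactone carbonyl. The step needs chemoselectivity, which the organochromium secures by adding to aldehydes only (lactones, exocyclic methylene and silyl ether are left alone), and ring closure instead of oligomerization, which high dilution and the turn imposed by the two rigid lactone rings secure.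

Step 16
Reactants: 26 (3S,6R,7S,8R,10R)-14-[tert-butyl(diphenyl)silyl]oxy-3-hydroxygermacra-4,11(13)-diene-12,8:15,6-diolide
Product: 27 (3S,6R,7S,8R,10R)-14-[tert-butyl(diphenyl)silyl]oxy-3-(2-methylpropanoyloxy)germacra-4,11(13)-diene-12,8:15,6-diolide
Conditions: (i-PrCO)2O, DMAP (cat.), pyridine, CH2Cl2, 0 → 25 °C
Reagents that add atoms: 2-methylpropanoic anhydride, CC(C)C(=O)OC(=O)C(C)C
Why: DMAP-catalyzed acylation of the secondary allylic alcohol by the anhydride proceeds with retention at C3 under conditions too mild to epimerize the bridged butenolide.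

Step 17
Reactants: 27 (3S,6R,7S,8R,10R)-14-[tert-butyl(diphenyl)silyl]oxy-3-(2-methylpropanoyloxy)germacra-4,11(13)-diene-12,8:15,6-diolide
Product: 28 (3S,6R,7S,8R,10R)-14-hydroxy-3-(2-methylpropanoyloxy)germacra-4,11(13)-diene-12,8:15,6-diolide (CNP0332805.1)
Conditions: HF·pyridine, pyridine, THF, 0 → 25 °C
Reagents that add atoms: none
Why: Fluoride-mediated cleavage of the silyl ether with buffered HF·pyridine is selective for the Si–O bond and leaves the isobutyrate, both lactones and the exocyclic methylene intact, giving the target.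

**Compound list**
1 | (4S)-4-benzyl-1,3-oxazolidin-2-one | O=C1N[C@@H](Cc2ccccc2)CO1 | starting material
2 | hex-5-enoyl chloride | C=CCCCC(=O)Cl | starting material
3 | (4S)-4-benzyl-3-(hex-5-enoyl)-1,3-oxazolidin-2-one | C=CCCCC(=O)N1[C@@H](Cc2ccccc2)COC1=O | intermediate
4 | tert-butyl bromoacetate | BrCC(=O)OC(C)(C)C | starting material
5 | tert-butyl (3R)-3-{[(4S)-4-benzyl-2-oxo-1,3-oxazolidin-3-yl]carbonyl}hept-6-enoate | C=CCC[C@H](CC(=O)OC(C)(C)C)C(=O)N1[C@@H](Cc2ccccc2)COC1=O | intermediate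
6 | tert-butyl (3R)-3-(hydroxymethyl)hept-6-enoate | C=CCC[C@H](CC(=O)OC(C)(C)C)CO | intermediate
7 | tert-butyl (3R)-3-({[tert-butyl(diphenyl)silyl]oxy}methyl)hept-6-enoate | C=CCC[C@H](CC(=O)OC(C)(C)C)CO[Si](c1ccccc1)(c1ccccc1)C(C)(C)C | intermediate
8 | (3R)-3-({[tert-butyl(diphenyl)silyl]oxy}methyl)hept-6-enal | C=CCC[C@H](CC=O)CO[Si](c1ccccc1)(c1ccccc1)C(C)(C)C | intermediate
9 | methyl 4-chloro-4-oxobutanoate | COC(=O)CCC(=O)Cl | starting material
10 | methyl 4-[(4S)-4-benzyl-2-oxo-1,3-oxazolidin-3-yl]-4-oxobutanoate | COC(=O)CCC(=O)N1[C@@H](Cc2ccccc2)COC1=O | intermediate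
11 | methyl (3S,4R,6R)-3-{[(4S)-4-benzyl-2-oxo-1,3-oxazolidin-3-yl]carbonyl}-6-({[tert-butyl(diphenyl)silyl]oxy}methyl)-4-hydroxydec-9-enoate | COC(=O)C[C@@H]([C@H](O)C[C@H](CO[Si](c1ccccc1)(c1ccccc1)C(C)(C)C)CCC=C)C(=O)N1[C@@H](Cc2ccccc2)COC1=O | intermediate
12 | (4S)-4-benzyl-3-{[(2R,3S)-2-[(2R)-2-({[tert-butyl(diphenyl)silyl]oxy}methyl)hex-5-en-1-yl]-5-oxooxolan-3-yl]carbonyl}-1,3-oxazolidin-2-one | O=C1O[C@H](C[C@H](CO[Si](c2ccccc2)(c2ccccc2)C(C)(C)C)CCC=C)[C@H](C1)C(=O)N1[C@@H](Cc2ccccc2)COC1=O | intermediate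
13 | (2R,3S)-2-[(2R)-2-({[tert-butyl(diphenyl)silyl]oxy}methyl)hex-5-en-1-yl]-5-oxooxolane-3-carboxylic acid | O=C1O[C@H](C[C@H](CO[Si](c2ccccc2)(c2ccccc2)C(C)(C)C)CCC=C)[C@H](C1)C(=O)O | intermediate
14 | (2R,3S)-2-[(2R)-2-({[tert-butyl(diphenyl)silyl]oxy}methyl)hex-5-en-1-yl]-5-oxooxolane-3,4-dicarboxylic acid (C4 epimers; magnesium chelate in the flask) | O=C1O[C@H](C[C@H](CO[Si](c2ccccc2)(c2ccccc2)C(C)(C)C)CCC=C)[C@H](C1C(=O)O)C(=O)O | intermediate
15 | (2R,3S)-2-[(2R)-2-({[tert-butyl(diphenyl)silyl]oxy}methyl)hex-5-en-1-yl]-4-methylidene-5-oxooxolane-3-carboxylic acid | C=C1C(=O)O[C@H](C[C@H](CO[Si](c2ccccc2)(c2ccccc2)C(C)(C)C)CCC=C)[C@H]1C(=O)O | intermediate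
16 | methyl prop-2-ynoate | C#CC(=O)OC | starting material
17 | tributyl(methoxy)stannane | CO[Sn](CCCC)(CCCC)CCCC | starting material
18 | methyl 3-(tributylstannyl)prop-2-ynoate | COC(=O)C#C[Sn](CCCC)(CCCC)CCCC | intermediate
19 | (2R,3S)-2-[(2R)-2-({[tert-butyl(diphenyl)silyl]oxy}methyl)hex-5-en-1-yl]-4-methylidene-5-oxooxolane-3-carbonyl chloride | C=C1C(=O)O[C@H](C[C@H](CO[Si](c2ccccc2)(c2ccccc2)C(C)(C)C)CCC=C)[C@H]1C(=O)Cl | intermediate
20 | methyl 4-[(2R,3S)-2-[(2R)-2-({[tert-butyl(diphenyl)silyl]oxy}methyl)hex-5-en-1-yl]-4-methylidene-5-oxooxolan-3-yl]-4-oxobut-2-ynoate | C=C1C(=O)O[C@H](C[C@H](CO[Si](c2ccccc2)(c2ccccc2)C(C)(C)C)CCC=C)[C@H]1C(=O)C#CC(=O)OC | intermediate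
21 | methyl (4S)-4-hydroxy-4-[(2R,3R)-2-[(2R)-2-({[tert-butyl(diphenyl)silyl]oxy}methyl)hex-5-en-1-yl]-4-methylidene-5-oxooxolan-3-yl]but-2-ynoate | C=C1C(=O)O[C@H](C[C@H](CO[Si](c2ccccc2)(c2ccccc2)C(C)(C)C)CCC=C)[C@H]1[C@H](O)C#CC(=O)OC | intermediate
22 | methyl (2E,4S)-4-hydroxy-4-[(2R,3R)-2-[(2R)-2-({[tert-butyl(diphenyl)silyl]oxy}methyl)hex-5-en-1-yl]-4-methylidene-5-oxooxolan-3-yl]-2-(tributylstannyl)but-2-enoate | C=C1C(=O)O[C@H](C[C@H](CO[Si](c2ccccc2)(c2ccccc2)C(C)(C)C)CCC=C)[C@H]1[C@H](O)/C=C(\C(=O)OC)[Sn](CCCC)(CCCC)CCCC | intermediate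
23 | (4S,5R)-5-[(2R)-2-({[tert-butyl(diphenyl)silyl]oxy}methyl)hex-5-en-1-yl]-3-methylidene-4-[(2S)-5-oxo-4-(tributylstannyl)-2,5-dihydrofuran-2-yl]oxolan-2-one | C=C1C(=O)O[C@H](C[C@H](CO[Si](c2ccccc2)(c2ccccc2)C(C)(C)C)CCC=C)[C@H]1[C@@H]1OC(=O)C([Sn](CCCC)(CCCC)CCCC)=C1 | intermediate
24 | (4S,5R)-5-[(2R)-2-({[tert-butyl(diphenyl)silyl]oxy}methyl)hex-5-en-1-yl]-4-[(2S)-4-iodo-5-oxo-2,5-dihydrofuran-2-yl]-3-methylideneoxolan-2-one | C=C1C(=O)O[C@H](C[C@H](CO[Si](c2ccccc2)(c2ccccc2)C(C)(C)C)CCC=C)[C@H]1[C@@H]1OC(=O)C(I)=C1 | intermediate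
25 | (4R)-4-({[tert-butyl(diphenyl)silyl]oxy}methyl)-5-[(2R,3S)-3-[(2S)-4-iodo-5-oxo-2,5-dihydrofuran-2-yl]-4-methylidene-5-oxooxolan-2-yl]pentanal | C=C1C(=O)O[C@H](C[C@H](CO[Si](c2ccccc2)(c2ccccc2)C(C)(C)C)CCC=O)[C@H]1[C@@H]1OC(=O)C(I)=C1 | intermediate
26 | (3S,6R,7S,8R,10R)-14-[tert-butyl(diphenyl)silyl]oxy-3-hydroxygermacra-4,11(13)-diene-12,8:15,6-diolide | C=C1C(=O)O[C@@H]2C[C@H](CO[Si](c3ccccc3)(c3ccccc3)C(C)(C)C)CC[C@H](O)C3=C[C@@H](OC3=O)[C@@H]12 | intermediate
27 | (3S,6R,7S,8R,10R)-14-[tert-butyl(diphenyl)silyl]oxy-3-(2-methylpropanoyloxy)germacra-4,11(13)-diene-12,8:15,6-diolide | C=C1C(=O)O[C@@H]2C[C@H](CO[Si](c3ccccc3)(c3ccccc3)C(C)(C)C)CC[C@H](OC(=O)C(C)C)C3=C[C@@H](OC3=O)[C@@H]12 | intermediate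
28 | (3S,6R,7S,8R,10R)-14-hydroxy-3-(2-methylpropanoyloxy)germacra-4,11(13)-diene-12,8:15,6-diolide (CNP0332805.1) | C=C1C(=O)O[C@@H]2C[C@H](CO)CC[C@H](OC(=O)C(C)C)C3=C[C@@H](OC3=O)[C@@H]12 | target

**Step count and risks**
Total step count: 17 (steps 6 and 10 are one-step side branches). Longest linear sequence: 15 steps (1–5, 7–9, 11–17).

Most likely to fail, first: step 15. The addition of the alkenylchromium to the C3 aldehyde may show poor facial selectivity, because chelation of the chromium alkoxide by the C15 lactone carbonyl could compete with the dipole-controlled arrangement and deliver the 3R carbinol. The fallback sets out from 25: the same closure is run and the carbinol is collected as the 3R epimer or as the epimer mixture, the 3-epi alcohol F1. Dess–Martin oxidation (NaHCO3-buffered CH2Cl2) converges this material to the C3 ketone F2, a 3-acylbutenolide. Corey–Bakshi–Shibata reduction with the (R)-methyl oxazaborolidine and catecholborane (toluene, −78 °C) then places C3 under reagent control, with the butenolide alkene as the large group, and the route is rejoined at 26.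

Second: step 12. Hydride or isopropoxide may add in conjugate fashion to the triple bond of 20, which is activated by both the ketone and the ester, instead of clean carbonyl reduction. The fallback sets out from 15 by way of acid chloride 19: Stille acylation with trimethyl[(tributylstannyl)ethynyl]silane (Pd2(dba)3, tri(2-furyl)phosphine, toluene) gives the silyl ynone F3, a standard substrate for the same transfer hydrogenation, which gives the propargylic alcohol F4. Protodesilylation (AgNO3 cat., aqueous acetone) gives the terminal alkyne F5, and oxidative methoxycarbonylation (PdCl2 cat., CuCl2, NaOAc, CO, MeOH, 25 °C) rejoins the route at 21.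

Third: step 11. The acid chloride 19 may enolize toward the ketene, which would scramble C7 or move the exocyclic double bond into the ring before the coupling takes place. The fallback sets out from 15: thiophenol and N,N'-dicyclohexylcarbodiimide (CH2Cl2, 0 °C) give the S-phenyl thioester F6, which is far less prone to ketene formation. A Liebeskind–Srogl-type coupling with stannane 18 (Pd2(dba)3, tri(2-furyl)phosphine, CuO2PPh2, THF, 25 °C) under neutral conditions rejoins the route at 20.

Further compounds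
F1 | step 15 | (3R,6R,7S,8R,10R)-14-[tert-butyl(diphenyl)silyl]oxy-3-hydroxygermacra-4,11(13)-diene-12,8:15,6-diolide (C3 epimer of 26) | C=C1C(=O)O[C@@H]2C[C@H](CO[Si](c3ccccc3)(c3ccccc3)C(C)(C)C)CC[C@@H](O)C3=C[C@@H](OC3=O)[C@@H]12
F2 | step 15 | (6R,7S,8R,10R)-14-[tert-butyl(diphenyl)silyl]oxy-3-oxogermacra-4,11(13)-diene-12,8:15,6-diolide | C=C1C(=O)O[C@@H]2C[C@H](CO[Si](c3ccccc3)(c3ccccc3)C(C)(C)C)CCC(=O)C3=C[C@@H](OC3=O)[C@@H]12
F3 | step 12 | (4S,5R)-5-[(2R)-2-({[tert-butyl(diphenyl)silyl]oxy}methyl)hex-5-en-1-yl]-3-methylidene-4-[3-(trimethylsilyl)prop-2-ynoyl]oxolan-2-one | C=C1C(=O)O[C@H](C[C@H](CO[Si](c2ccccc2)(c2ccccc2)C(C)(C)C)CCC=C)[C@H]1C(=O)C#C[Si](C)(C)C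
F4 | step 12 | (4R,5R)-5-[(2R)-2-({[tert-butyl(diphenyl)silyl]oxy}methyl)hex-5-en-1-yl]-4-[(1S)-1-hydroxy-3-(trimethylsilyl)prop-2-yn-1-yl]-3-methylideneoxolan-2-one | C=C1C(=O)O[C@H](C[C@H](CO[Si](c2ccccc2)(c2ccccc2)C(C)(C)C)CCC=C)[C@H]1[C@H](O)C#C[Si](C)(C)C
F5 | step 12 | (4R,5R)-5-[(2R)-2-({[tert-butyl(diphenyl)silyl]oxy}methyl)hex-5-en-1-yl]-4-[(1S)-1-hydroxyprop-2-yn-1-yl]-3-methylideneoxolan-2-one | C=C1C(=O)O[C@H](C[C@H](CO[Si](c2ccccc2)(c2ccccc2)C(C)(C)C)CCC=C)[C@H]1[C@H](O)C#C
F6 | step 11 | S-phenyl (2R,3S)-2-[(2R)-2-({[tert-butyl(diphenyl)silyl]oxy}methyl)hex-5-en-1-yl]-4-methylidene-5-oxooxolane-3-carbothioate | C=C1C(=O)O[C@H](C[C@H](CO[Si](c2ccccc2)(c2ccccc2)C(C)(C)C)CCC=C)[C@H]1C(=O)Sc1ccccc1
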